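**Plan** (TBS = tert-butyldimethylsilyl; isochroman-1-one numbering C1, O2, C3, C4; side chain C1' on C3 out to the C5' methyl)

1. Cuts: the C3–C1' bond together with the lactone O2–C1 bond; then the side-chain ester O–C(=O) bond; then the aryl–C4 bond (Claisen rearrangement) and the terminal C=C of an allyl group (ozonolysis).
2. Enabling feature: C3, the oxygen-bearing sp3 carbon of lactone ring B, sits between benzylic C4 and C1' and closes a six-membered ring with C1. As an aldehyde carbon it accepts an alkenyl nucleophile at C1', and the alkoxide formed is O2, placed to close ring B on the ortho ester.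
3. Forward, aryl half: ring A is bought as methyl 2,5-dihydroxybenzoate; O-allylation and Claisen rearrangement put C4 and C3 on the ring; silylation and ozonolysis give the arylacetaldehyde.
4. Forward, chain half and union: (R)-pent-4-yn-2-ol gives the E-vinyl iodide, which is esterified with 5-O-TBS (R)-mevalonic acid from (R)-mevalonolactone. Asymmetric chromium/nickel alkenylation joins the halves and ring B closes by lactonisation; alkene hydrogenation and global desilylation finish.
5. Stereochemistry: C3 from the chiral ligand on chromium in the coupling; C4' from (R)-pent-4-yn-2-ol; the tertiary carbinol from (R)-mevalonolactone.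

Key step: step 8

Assumption: the ligand enantiomer used in step 8 is the one that directs attack to the Re face of the aldehyde; the sense of induction is to be established in a model coupling.

**Route**

Step 1
Reactants: 1 methyl 2,5-dihydroxybenzoate; 2 allyl bromide
Product: 3 methyl 5-(allyloxy)-2-hydroxybenzoate
Conditions: K2CO3, acetone, reflux
Reagents that add atoms: none
Why: Williamson etherification; the 2-OH is held in a hydrogen bond to the ester carbonyl, so the 5-OH should be alkylated selectively.

Step 2
Reactants: 3 methyl 5-(allyloxy)-2-hydroxybenzoate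
Product: 4 methyl 2-allyl-3,6-dihydroxybenzoate
Conditions: PhNEt2, 200 °C, Ar
Reagents that add atoms: none
Why: Aromatic Claisen rearrangement ([3,3] shift, then tautomerisation); migration to the ortho carbon between the ether oxygen and the ester should prevail, because a meta acceptor group and the bond fixation of the chelated salicylate both favour that position.

Step 3
Reactants: 4 methyl 2-allyl-3,6-dihydroxybenzoate
Product: 5 methyl 2-allyl-3,6-bis(tert-butyldimethylsilyloxy)benzoate
Conditions: TBSCl, imidazole, DMAP (cat.), DMF, 40 °C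
Reagents that add atoms: tert-butyldimethylsilyl chloride CC(C)(C)[Si](C)(C)Cl
Why: Standard silylation of phenols; the chelated hydroxyl is slower but should react with DMAP and gentle warming, and the allyl group and ester are inert.

Step 4
Reactants: 5 methyl 2-allyl-3,6-bis(tert-butyldimethylsilyloxy)benzoate
Product: 7 methyl 3,6-bis(tert-butyldimethylsilyloxy)-2-(2-oxoethyl)benzoate, via ozonide 6 (not isolated)
Conditions: O3, CH2Cl2, −78 °C (Sudan red 7B end point); then PPh3, −78 °C to rt
Reagents that add atoms: ozone [O-][O+]=O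
Why: Ozonolysis with reductive work-up; the terminal alkene reacts far faster than the silylated arene at −78 °C, and the arylacetaldehyde is carried on without storage.

Step 5
Reactants: 8 (R)-mevalonolactone
Product: 11 (R)-5-(tert-butyldimethylsilyloxy)-3-hydroxy-3-methylpentanoic acid, via sodium (R)-mevalonate 9 (not isolated), via silyl ester 10 (not isolated)
Conditions: NaOH (1.0 equiv), H2O/THF, rt, evaporate; TBSCl, imidazole, DMF, rt; aq. citric acid/THF, 0 °C
Reagents that add atoms: sodium hydroxide [Na+].[OH-]; tert-butyldimethylsilyl chloride CC(C)(C)[Si](C)(C)Cl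
Why: Saponification opens the lactone, silylation caps the primary hydroxyl and the carboxylate while the tertiary hydroxyl is too hindered, and the labile silyl ester is hydrolysed on mild acidic work-up; the quaternary stereocentre is not touched.

Step 6
Reactants: 12 (R)-pent-4-yn-2-ol
Product: 14 (2R,4E)-5-iodopent-4-en-2-ol, via alkenylzirconocene 13 (not isolated)
Conditions: Cp2Zr(H)Cl (2.3 equiv), THF, rt; then I2, 0 °C
Reagents that add atoms: iodine II
Why: Hydrozirconation and iodinolysis; the first equivalent of hydride is consumed by the hydroxyl, syn addition of Zr–H places zirconium on the terminal carbon, and iodine cleaves the C–Zr bond with retention to give the E-iodide, with the carbinol centre untouched.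

Step 7
Reactants: 14 (2R,4E)-5-iodopent-4-en-2-ol; 11 (R)-5-(tert-butyldimethylsilyloxy)-3-hydroxy-3-methylpentanoic acid
Product: 15 (2R,4E)-5-iodopent-4-en-2-yl (3R)-5-(tert-butyldimethylsilyloxy)-3-hydroxy-3-methylpentanoate
Conditions: DIC, DMAP (cat.), CH2Cl2, 0 °C to rt
Reagents that add atoms: none
Why: Steglich esterification; the secondary alcohol is acylated through the acylpyridinium ion with its C–O bond intact (retention), and the hindered tertiary hydroxyl of 11 should not compete.

Step 8
Reactants: 7 methyl 3,6-bis(tert-butyldimethylsilyloxy)-2-(2-oxoethyl)benzoate; 15 (2R,4E)-5-iodopent-4-en-2-yl (3R)-5-(tert-butyldimethylsilyloxy)-3-hydroxy-3-methylpentanoate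
Product: 17 (2R,4E)-5-[(3S)-5,8-bis(tert-butyldimethylsilyloxy)-1-oxoisochroman-3-yl]pent-4-en-2-yl (3R)-5-(tert-butyldimethylsilyloxy)-3-hydroxy-3-methylpentanoate, via hydroxy ester 16 (not isolated)
Conditions: CrCl2 (10 mol%), N-[2-(4-isopropyl-4,5-dihydrooxazol-2-yl)-6-methylphenyl]methanesulfonamide (11 mol%, whichever enantiomer leads to the 3S lactone), 1,8-bis(dimethylamino)naphthalene (11 mol%), NiCl2·(2,9-dimethyl-1,10-phenanthroline) (2 mol%), Mn, Cp2ZrCl2, LiCl, MeCN, rt; aqueous work-up; then PPTS (cat.), PhMe, 50 °C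
Reagents that add atoms: none
Why: Nozaki–Hiyama–Kishi mechanism: zerovalent nickel inserts into the C–I bond of 15 with retention of the E geometry, the alkenyl group passes to chromium, and the ligand-bound alkenylchromium species (trivalent chromium) adds to the aldehyde carbon of 7 to make the C3–C1' bond, while Cp2ZrCl2 takes the alkoxide from chromium and Mn returns chromium to the divalent state. The closest known reaction type is the catalytic asymmetric chromium/nickel alkenylation of aliphatic aldehydes with oxazoline sulfonamide ligands, here followed by acid-catalysed lactonisation of a 2-(2-hydroxyalkyl)benzoate. Ring B closes by 6-exo-trig acyl substitution: the new C3 hydroxyl of 16 attacks the ortho ester carbonyl C1 and methanol leaves, and since the C3–O bond is never broken the configuration from the addition is kept. C3 is set under catalyst control, the chiral chromium complex delivering the alkenyl group to the Re face of the aldehyde (descriptor S at this stage because the vinyl carbon outranks C4, R after hydrogenation); the C4' centre of 15 lies four bonds away and should not influence the outcome. The step needs chemoselectivity for the aldehyde over the two esters and the free tertiary hydroxyl and must not enolise the arylacetaldehyde, which the weakly basic, aldehyde-selective alkenylchromium reagent secures; it also needs facial selectivity, which rests on the ligand alone.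

Step 9
Reactants: 17 (2R,4E)-5-[(3S)-5,8-bis(tert-butyldimethylsilyloxy)-1-oxoisochroman-3-yl]pent-4-en-2-yl (3R)-5-(tert-butyldimethylsilyloxy)-3-hydroxy-3-methylpentanoate
Product: 18 (2R)-5-[(3R)-5,8-bis(tert-butyldimethylsilyloxy)-1-oxoisochroman-3-yl]pentan-2-yl (3R)-5-(tert-butyldimethylsilyloxy)-3-hydroxy-3-methylpentanoate
Conditions: H2 (4 atm), Rh(PPh3)3Cl (10 mol%), PhH/EtOH, rt
Reagents that add atoms: none
Why: Homogeneous hydrogenation of the disubstituted alkene; the rhodium catalyst is chosen over palladium on carbon because it should saturate the C1'=C2' bond without hydrogenolysis of the allylic lactone C3–O bond, and no stereocentre is touched (the C3 descriptor changes to R only by priority).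

Step 10
Reactants: 18 (2R)-5-[(3R)-5,8-bis(tert-butyldimethylsilyloxy)-1-oxoisochroman-3-yl]pentan-2-yl (3R)-5-(tert-butyldimethylsilyloxy)-3-hydroxy-3-methylpentanoate
Product: 19 (2R)-5-[(3R)-5,8-dihydroxy-1-oxoisochroman-3-yl]pentan-2-yl (3R)-3,5-dihydroxy-3-methylpentanoate (target)
Conditions: HF·pyridine, pyridine, THF, 0 °C to rt, Ar; quench Me3SiOMe, evaporate
Reagents that add atoms: none
Why: Global fluoride-mediated desilylation of the two aryl silyl ethers and the primary silyl ether; the pyridine buffer and non-aqueous quench are meant to keep the freed 5-hydroxy ester from acyl transfer and the hydroquinone from air oxidation.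

**Compound list**

1 | methyl 2,5-dihydroxybenzoate | COC(=O)c1cc(O)ccc1O | starting material
2 | allyl bromide | C=CCBr | starting material
3 | methyl 5-(allyloxy)-2-hydroxybenzoate | COC(=O)c1cc(OCC=C)ccc1O | intermediate
4 | methyl 2-allyl-3,6-dihydroxybenzoate | COC(=O)c1c(CC=C)c(O)ccc1O | intermediate
5 | methyl 2-allyl-3,6-bis(tert-butyldimethylsilyloxy)benzoate | COC(=O)c1c(CC=C)c(O[Si](C)(C)C(C)(C)C)ccc1O[Si](C)(C)C(C)(C)C | intermediate
6 | ozonide of 5 (1,2,4-trioxolan-3-ylmethyl arene, not isolated) | COC(=O)c1c(CC2OCOO2)c(O[Si](C)(C)C(C)(C)C)ccc1O[Si](C)(C)C(C)(C)C | intermediate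
7 | methyl 3,6-bis(tert-butyldimethylsilyloxy)-2-(2-oxoethyl)benzoate | COC(=O)c1c(CC=O)c(O[Si](C)(C)C(C)(C)C)ccc1O[Si](C)(C)C(C)(C)C | intermediate
8 | (R)-mevalonolactone | O=C1C[C@](C)(O)CCO1 | starting material
9 | sodium (R)-3,5-dihydroxy-3-methylpentanoate (sodium (R)-mevalonate, not isolated) | [Na+].[O-]C(=O)C[C@](C)(O)CCO | intermediate
10 | tert-butyldimethylsilyl (R)-5-(tert-butyldimethylsilyloxy)-3-hydroxy-3-methylpentanoate (not isolated) | CC(C)(C)[Si](C)(C)OC(=O)C[C@](C)(O)CCO[Si](C)(C)C(C)(C)C | intermediate
11 | (R)-5-(tert-butyldimethylsilyloxy)-3-hydroxy-3-methylpentanoic acid | OC(=O)C[C@](C)(O)CCO[Si](C)(C)C(C)(C)C | intermediate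
12 | (R)-pent-4-yn-2-ol | C[C@H](CC#C)O | starting material
13 | [(1E,4R)-4-(chlorozirconocenyloxy)pent-1-en-1-yl]zirconocene chloride (not isolated) | C[C@H](C/C=C/[Zr](Cl)(C1C=CC=C1)C1C=CC=C1)O[Zr](Cl)(C1C=CC=C1)C1C=CC=C1 | intermediate
14 | (2R,4E)-5-iodopent-4-en-2-ol | C[C@H](C/C=C/I)O | intermediate
15 | (2R,4E)-5-iodopent-4-en-2-yl (3R)-5-(tert-butyldimethylsilyloxy)-3-hydroxy-3-methylpentanoate | C[C@H](C/C=C/I)OC(=O)C[C@](C)(O)CCO[Si](C)(C)C(C)(C)C | intermediate
16 | methyl 3,6-bis(tert-butyldimethylsilyloxy)-2-[(2S,3E,6R)-2-hydroxy-6-{[(3R)-5-(tert-butyldimethylsilyloxy)-3-hydroxy-3-methylpentanoyl]oxy}hept-3-en-1-yl]benzoate (not isolated) | C[C@H](C/C=C/[C@@H](O)Cc1c(O[Si](C)(C)C(C)(C)C)ccc(O[Si](C)(C)C(C)(C)C)c1C(=O)OC)OC(=O)C[C@](C)(O)CCO[Si](C)(C)C(C)(C)C | intermediate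
17 | (2R,4E)-5-[(3S)-5,8-bis(tert-butyldimethylsilyloxy)-1-oxoisochroman-3-yl]pent-4-en-2-yl (3R)-5-(tert-butyldimethylsilyloxy)-3-hydroxy-3-methylpentanoate | C[C@H](C/C=C/[C@@H]1Cc2c(O[Si](C)(C)C(C)(C)C)ccc(O[Si](C)(C)C(C)(C)C)c2C(=O)O1)OC(=O)C[C@](C)(O)CCO[Si](C)(C)C(C)(C)C | intermediate
18 | (2R)-5-[(3R)-5,8-bis(tert-butyldimethylsilyloxy)-1-oxoisochroman-3-yl]pentan-2-yl (3R)-5-(tert-butyldimethylsilyloxy)-3-hydroxy-3-methylpentanoate | C[C@H](CCC[C@@H]1Cc2c(O[Si](C)(C)C(C)(C)C)ccc(O[Si](C)(C)C(C)(C)C)c2C(=O)O1)OC(=O)C[C@](C)(O)CCO[Si](C)(C)C(C)(C)C | intermediate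
19 | (2R)-5-[(3R)-5,8-dihydroxy-1-oxoisochroman-3-yl]pentan-2-yl (3R)-3,5-dihydroxy-3-methylpentanoate | C[C@H](CCC[C@@H]1Cc2c(O)ccc(O)c2C(=O)O1)OC(=O)C[C@](C)(O)CCO | target

**Count and risks**

Total step count: 10. Longest linear sequence: 7 (steps 1, 2, 3, 4, 8, 9, 10).

Step 8. What may go wrong: the chiral chromium complex may discriminate poorly between the faces of an unbranched arylacetaldehyde, or the aldehyde may self-condense or cyclise to an isocoumarin before it couples. The fallback sets out from aldehyde 7 and acid 11 and comes back to the route at 18. Asymmetric allylboration of 7 with (+)-Ipc2B(allyl) (Et2O, −78 °C, ethanolamine work-up; Re-face delivery by the reagent) should give methyl 3,6-bis(tert-butyldimethylsilyloxy)-2-[(2R)-2-hydroxypent-4-en-1-yl]benzoate F1. PPTS in toluene should close it to (3R)-3-allyl-5,8-bis(tert-butyldimethylsilyloxy)isochroman-1-one F2. Separately, acid 11 is esterified (DIC, DMAP, CH2Cl2) with purchased (R)-but-3-en-2-ol F3 to give (R)-but-3-en-2-yl (3R)-5-(tert-butyldimethylsilyloxy)-3-hydroxy-3-methylpentanoate F4. Cross-metathesis of F2 with an excess of F4 (second-generation Grubbs catalyst, CH2Cl2, 40 °C) should give (2R,3E)-5-[(3R)-5,8-bis(tert-butyldimethylsilyloxy)-1-oxoisochroman-3-yl]pent-3-en-2-yl (3R)-5-(tert-butyldimethylsilyloxy)-3-hydroxy-3-methylpentanoate F5. Hydrogenation of F5 over Rh(PPh3)3Cl as in step 9 gives 18.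

Step 2. What may go wrong: the allyl group may migrate in part to the other ortho carbon (away from the ester), giving a regioisomer that is hard to separate. The fallback sets out from 1 and comes back at 4. Oxidation of 1 with Ag2O (MgSO4, Et2O, rt) should give methyl 3,6-dioxocyclohexa-1,4-diene-1-carboxylate F6, used at once. Conjugate addition of allyltributylstannane (CH2Cl2, −78 °C to 0 °C) is expected at the ring CH next to the ester-bearing carbon, which is β to both the quinone carbonyl and the ester. Tautomerisation of the adduct on work-up then gives 4 with the regiochemistry fixed by the quinone.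

Step 5. What may go wrong: silylation of the sparingly soluble carboxylate salt may stay incomplete, and the unsilylated hydroxy acid closes back to the lactone on acidification. The fallback sets out from 8 and comes back at 11. Opening of 8 with KOH (MeOH/H2O, evaporate) gives potassium (R)-3,5-dihydroxy-3-methylpentanoate F7, and alkylation with benzyl bromide in DMF should give benzyl (R)-3,5-dihydroxy-3-methylpentanoate F8. Silylation of the primary hydroxyl (TBSCl, imidazole, DMF) gives benzyl (R)-5-(tert-butyldimethylsilyloxy)-3-hydroxy-3-methylpentanoate F9. Hydrogenolysis of the benzyl ester (H2, Pd/C, EtOAc) then releases 11 under neutral conditions.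

**Further compounds**

F1 | step 8 | methyl 3,6-bis(tert-butyldimethylsilyloxy)-2-[(2R)-2-hydroxypent-4-en-1-yl]benzoate | C=CC[C@@H](O)Cc1c(O[Si](C)(C)C(C)(C)C)ccc(O[Si](C)(C)C(C)(C)C)c1C(=O)OC
F2 | step 8 | (3R)-3-allyl-5,8-bis(tert-butyldimethylsilyloxy)isochroman-1-one | C=CC[C@@H]1Cc2c(O[Si](C)(C)C(C)(C)C)ccc(O[Si](C)(C)C(C)(C)C)c2C(=O)O1
F3 | step 8 | (R)-but-3-en-2-ol (purchased) | C[C@H](C=C)O
F4 | step 8 | (R)-but-3-en-2-yl (3R)-5-(tert-butyldimethylsilyloxy)-3-hydroxy-3-methylpentanoate | C[C@H](C=C)OC(=O)C[C@](C)(O)CCO[Si](C)(C)C(C)(C)C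
F5 | step 8 | (2R,3E)-5-[(3R)-5,8-bis(tert-butyldimethylsilyloxy)-1-oxoisochroman-3-yl]pent-3-en-2-yl (3R)-5-(tert-butyldimethylsilyloxy)-3-hydroxy-3-methylpentanoate | C[C@H](/C=C/C[C@@H]1Cc2c(O[Si](C)(C)C(C)(C)C)ccc(O[Si](C)(C)C(C)(C)C)c2C(=O)O1)OC(=O)C[C@](C)(O)CCO[Si](C)(C)C(C)(C)C
F6 | step 2 | methyl 3,6-dioxocyclohexa-1,4-diene-1-carboxylate | COC(=O)C1=CC(=O)C=CC1=O
F7 | step 5 | potassium (R)-3,5-dihydroxy-3-methylpentanoate | [K+].[O-]C(=O)C[C@](C)(O)CCO
F8 | step 5 | benzyl (R)-3,5-dihydroxy-3-methylpentanoate | O=C(C[C@](C)(O)CCO)OCc1ccccc1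
F9 | step 5 | benzyl (R)-5-(tert-butyldimethylsilyloxy)-3-hydroxy-3-methylpentanoate | O=C(C[C@](C)(O)CCO[Si](C)(C)C(C)(C)C)OCc1ccccc1
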